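**Strategy.** Ring A is built, not bought. Cutting its C1–C2 and C5–C6 bonds (C1 = butyryl carbon, C5 = bridge carbon) gives a 1-methoxy-1,3-bis(trimethylsilyloxy)diene that already carries the ring-B benzyl group on its terminus, and a 1-benzyloxy ynone. One (4+2) cycloaddition–aromatisation then sets all six substituents of ring A. It uses the alternation of the three ring-A oxygens (C2, C4, C6) with butyryl (C1), methyl (C3) and the bridge CH2 (C5), so the diarylmethane link is never made by arene–formaldehyde coupling. The diene comes from a δ-aryl β-keto ester made by aldol addition and ionic deoxygenation; ring B is butyrylated last.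

Key step: step 11

Remark on the chemistry: the target is achiral. Compounds 8, 9, 21 and 23 carry stereocentres, and 10 and 12 a C=C bond of undefined geometry; all are erased later, so these compounds are carried as mixtures. Ring A is numbered C1 (butyryl) to C6, ring B C1' (bridge) to C6'. The bridge carbon is attached as an aldehyde (steps 4 and 5) because a 2,4,6-trioxygenated benzyl halide would be expected to ionise and self-condense.

**Step 1**
Reactants: 1 2-methylphloroglucinol (2-methylbenzene-1,3,5-triol)
Product: 3 2,4,6-trihydroxy-3-methylbenzaldehyde, via aryl iminium chloride 2 (not isolated)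
Conditions: POCl3 (1.1 equiv), DMF (1.2 equiv), EtOAc, 0→20 °C; then H2O, 60 °C
Reagents that add atoms: N,N-dimethylformamide CN(C)C=O; water O
Why: Vilsmeier–Haack formylation of an activated arene; the two free ring carbons of 1 are equivalent by symmetry, so only one aldehyde can form, and the iminium group of 2 deactivates the ring against a second attack.

**Step 2**
Reactants: 3 2,4,6-trihydroxy-3-methylbenzaldehyde
Product: 4 2,6-dihydroxy-4-methoxy-3-methylbenzaldehyde
Conditions: MeI (1.05 equiv), Li2CO3 (1.1 equiv), DMF, 40 °C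
Reagents that add atoms: iodomethane CI
Why: Williamson ether synthesis under weak-base control; the hydroxyl para to the formyl group is the most acidic and the only one that cannot chelate the carbonyl oxygen, so the mono-phenoxide should be methylated there.

**Step 3**
Reactants: 4 2,6-dihydroxy-4-methoxy-3-methylbenzaldehyde
Product: 5 2,6-bis(benzyloxy)-4-methoxy-3-methylbenzaldehyde
Conditions: BnBr (2.4 equiv), K2CO3 (3 equiv), Bu4NI (cat.), DMF, 60 °C
Reagents that add atoms: benzyl bromide BrCc1ccccc1
Why: Williamson etherification of the two remaining carbonyl-flanked phenols, which only needs the stronger base and heat; no positional isomer is possible.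

**Step 4**
Reactants: 5 2,6-bis(benzyloxy)-4-methoxy-3-methylbenzaldehyde; 6 methyl 2-methyl-3-oxobutanoate
Product: 8 methyl 5-[2,6-bis(benzyloxy)-4-methoxy-3-methylphenyl]-5-hydroxy-2-methyl-3-oxopentanoate, via dilithium dianion 7 (not isolated)
Conditions: LiN(i-Pr)2 (2.1 equiv), THF, −78→0 °C; then 5, −78 °C; AcOH, −78 °C
Reagents that add atoms: none
Why: Aldol addition of a β-keto ester dianion, which reacts at its terminal carbon with the non-enolisable aldehyde; the two new stereocentres are left uncontrolled because C5 is deoxygenated in step 5 and C2 becomes sp2 in step 6.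

**Step 5**
Reactants: 8 methyl 5-[2,6-bis(benzyloxy)-4-methoxy-3-methylphenyl]-5-hydroxy-2-methyl-3-oxopentanoate
Product: 9 methyl 5-[2,6-bis(benzyloxy)-4-methoxy-3-methylphenyl]-2-methyl-3-oxopentanoate
Conditions: Et3SiH (3 equiv), CF3CO2H (5 equiv), CH2Cl2, −20→0 °C
Reagents that add atoms: none
Why: Ionic hydrogenation; the 2,4,6-trioxygenated benzylic alcohol ionises readily and the cation is reduced by the silane, the same capture used to scavenge trialkoxybenzyl cations in acidolytic deprotections, while benzyl ethers and the β-keto ester should tolerate brief cold acid.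

**Step 6**
Reactants: 9 methyl 5-[2,6-bis(benzyloxy)-4-methoxy-3-methylphenyl]-2-methyl-3-oxopentanoate
Product: 10 methyl 5-[2,6-bis(benzyloxy)-4-methoxy-3-methylphenyl]-2-methyl-3-(trimethylsilyloxy)pent-2-enoate
Conditions: Me3SiCl (1.5 equiv), Et3N (1.6 equiv), toluene, 20 °C; filtration under argon
Reagents that add atoms: chlorotrimethylsilane C[Si](C)(C)Cl
Why: O-silylation of the enolisable β-keto ester (silyl enol ether formation), the usual first stage towards 1-alkoxy-1,3-bis(silyloxy)dienes, also for 2-alkyl β-keto esters.

**Step 7**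
Reactants: 10 methyl 5-[2,6-bis(benzyloxy)-4-methoxy-3-methylphenyl]-2-methyl-3-(trimethylsilyloxy)pent-2-enoate
Product: 12 (3Z)-5-[2,6-bis(benzyloxy)-4-methoxy-3-methylphenyl]-1-methoxy-2-methyl-1,3-bis(trimethylsilyloxy)penta-1,3-diene, via lithium dienolate 11 (not isolated)
Conditions: LiN(i-Pr)2 (1.3 equiv), THF, −78 °C; Me3SiCl (1.5 equiv), −78→20 °C; hexane, filtration, no aqueous work-up, used crude
Reagents that add atoms: chlorotrimethylsilane C[Si](C)(C)Cl
Why: γ-Deprotonation of the β-silyloxy enoate at the CH2 next to the enol ether carbon and O-silylation of the dienolate (silyl ketene acetal formation); the (3Z) geometry is the one such dienolates normally give and the C1=C2 geometry is immaterial.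

**Step 8**
Reactants: 13 benzyl alcohol; 14 trichloroethylene
Product: 17 benzyl (E)-1,2-dichlorovinyl ether, via potassium benzyloxide 15 (not isolated), via dichloroacetylene 16 (not isolated)
Conditions: KH (1.2 equiv), THF, 0 °C; then 14, −50→20 °C
Reagents that add atoms: none
Why: Base-induced loss of HCl from trichloroethylene followed by anti-addition of the alkoxide to the dichloroacetylene formed (elimination–addition), which gives the (E)-dichlorovinyl ether.

**Step 9**
Reactants: 17 benzyl (E)-1,2-dichlorovinyl ether; 18 butanal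
Product: 21 racemic 1-(benzyloxy)hex-1-yn-3-ol, via benzyl chloroethynyl ether 19 (not isolated), via lithium benzyloxyacetylide 20 (not isolated)
Conditions: n-BuLi (2.2 equiv), THF, −78 °C; then 18, −78 °C; aq. NaHCO3
Reagents that add atoms: none
Why: Dehydrochlorination and chlorine–lithium exchange give the lithium alkoxyacetylide, which adds to the aldehyde (acetylide 1,2-addition); the carbinol centre is not controlled because it is oxidised in step 10, and the basic quench avoids Meyer–Schuster rearrangement.

**Step 10**
Reactants: 21 racemic 1-(benzyloxy)hex-1-yn-3-ol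
Product: 22 1-(benzyloxy)hex-1-yn-3-one
Conditions: activated MnO2 (15 equiv), CH2Cl2, 0→20 °C; filtration through Celite, used at once
Reagents that add atoms: none
Why: Oxidation of a propargylic alcohol by MnO2 under neutral, non-aqueous conditions, chosen because the ynol ether is sensitive to acid and water.

**Step 11**
Reactants: 12 (3Z)-5-[2,6-bis(benzyloxy)-4-methoxy-3-methylphenyl]-1-methoxy-2-methyl-1,3-bis(trimethylsilyloxy)penta-1,3-diene; 22 1-(benzyloxy)hex-1-yn-3-one
Product: 24 1-[2-(benzyloxy)-3-{[2,6-bis(benzyloxy)-4-methoxy-3-methylphenyl]methyl}-4,6-dihydroxy-5-methylphenyl]butan-1-one, via cycloadduct 23 (not isolated)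
Conditions: 22 (1.5 equiv), toluene (1 M), 20→40 °C, dark, argon; then 1 M HCl, THF, 0→20 °C
Reagents that add atoms: none
Why: Proposed new method: the terminal carbon C4 of the electron-rich diene 12 should bond to the benzyloxy-bearing alkyne carbon of 22 (the conjugate position of the ynone) and the ester-derived carbon C1 to the acyl-bearing alkyne carbon, either as a strongly asynchronous Diels–Alder reaction or as a Mukaiyama–Michael addition whose allenolate collapses at once onto the dialkoxycarbenium carbon; acid then expels methanol from the mixed silyl ketal of 23, cleaves both O–Si bonds and the dienone tautomerises to the phenol. The closest known reaction is the Diels–Alder reaction and aromatisation of 1-alkoxy-1,3-bis(silyloxy)dienes with acetylenic ketones and esters, which places the acyl group ortho to one new hydroxyl and para to the other in the same way; an oxygen-substituted ynone and a hexasubstituted arene extend it. Ring A is closed as a six-membered carbocycle by (4+2) cycloaddition, in the stepwise picture by a 6-exo-trig attack of the allenolate carbon on C1. No stereocentre remains, since the two sp3 carbons of 23 form without control and both become aromatic. The step needs head-to-tail regioselectivity and (4+2) rather than (3+3) periselectivity: the first is secured by the push–pull polarisation of 22 (oxygen-bearing carbon electrophilic) matched to the largest donor coefficient at C4 of 12, the second by the absence of a Lewis acid and by the C2 methyl group, which disfavours bonding of C2 to the ketone carbon. The (3Z) geometry keeps the arylmethyl group on the outside of the s-cis diene, and working at or below 40 °C is meant to avoid the sigmatropic shift of the benzyl alkynyl ether.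

**Step 12**
Reactants: 24 1-[2-(benzyloxy)-3-{[2,6-bis(benzyloxy)-4-methoxy-3-methylphenyl]methyl}-4,6-dihydroxy-5-methylphenyl]butan-1-one
Product: 25 1-{3-[(2,6-dihydroxy-4-methoxy-3-methylphenyl)methyl]-2,4,6-trihydroxy-5-methylphenyl}butan-1-one
Conditions: H2 (1 atm), 10% Pd/C, EtOAc–MeOH, 20 °C; handled under argon
Reagents that add atoms: none
Why: Catalytic hydrogenolysis of three aryl benzyl ethers; the chelated aryl ketone and the diarylmethane C–C bonds should not be reduced under these mild conditions.

**Step 13**
Reactants: 25 1-{3-[(2,6-dihydroxy-4-methoxy-3-methylphenyl)methyl]-2,4,6-trihydroxy-5-methylphenyl}butan-1-one; 26 butanenitrile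
Product: 28 1-{3-[(3-butanoyl-2,6-dihydroxy-4-methoxy-5-methylphenyl)methyl]-2,4,6-trihydroxy-5-methylphenyl}butan-1-one (target), via ketiminium chloride 27 (not isolated)
Conditions: 26 (3 equiv), ZnCl2, HCl (g), Et2O–1,4-dioxane, 0 °C; then H2O, 90 °C
Reagents that add atoms: water O
Why: Houben–Hoesch acylation; C5' of ring B (ortho to OMe and OH, para to OH) is the only unsubstituted aromatic carbon of 25, so the nitrilium electrophile can enter nowhere else, and hydrolysis of ketiminium salt 27 gives the ketone.

**Compound list**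

1 | 2-methylphloroglucinol | Cc1c(O)cc(O)cc1O | starting material
2 | [(2,4,6-trihydroxy-3-methylphenyl)methylidene]dimethylammonium chloride | C[N+](C)=Cc1c(O)cc(O)c(C)c1O.[Cl-] | intermediate (not isolated)
3 | 2,4,6-trihydroxy-3-methylbenzaldehyde | O=Cc1c(O)cc(O)c(C)c1O | intermediate
4 | 2,6-dihydroxy-4-methoxy-3-methylbenzaldehyde | O=Cc1c(O)cc(OC)c(C)c1O | intermediate
5 | 2,6-bis(benzyloxy)-4-methoxy-3-methylbenzaldehyde | O=Cc1c(OCc2ccccc2)cc(OC)c(C)c1OCc1ccccc1 | intermediate
6 | methyl 2-methyl-3-oxobutanoate | CC(=O)C(C)C(=O)OC | starting material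
7 | dilithium dianion of 6 (1,3-dienediolate form) | C=C(O[Li])C(C)=C(O[Li])OC | intermediate (not isolated)
8 | methyl 5-[2,6-bis(benzyloxy)-4-methoxy-3-methylphenyl]-5-hydroxy-2-methyl-3-oxopentanoate (diastereomer mixture, racemic) | COC(=O)C(C)C(=O)CC(O)c1c(OCc2ccccc2)c(C)c(OC)cc1OCc1ccccc1 | intermediate
9 | methyl 5-[2,6-bis(benzyloxy)-4-methoxy-3-methylphenyl]-2-methyl-3-oxopentanoate (racemic) | COC(=O)C(C)C(=O)CCc1c(OCc2ccccc2)c(C)c(OC)cc1OCc1ccccc1 | intermediate
10 | methyl 5-[2,6-bis(benzyloxy)-4-methoxy-3-methylphenyl]-2-methyl-3-(trimethylsilyloxy)pent-2-enoate (E/Z mixture) | COC(=O)C(C)=C(CCc1c(OCc2ccccc2)c(C)c(OC)cc1OCc1ccccc1)O[Si](C)(C)C | intermediate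
11 | lithium dienolate of 10 | COC(O[Li])=C(C)C(O[Si](C)(C)C)=CCc1c(OCc2ccccc2)c(C)c(OC)cc1OCc1ccccc1 | intermediate (not isolated)
12 | (3Z)-5-[2,6-bis(benzyloxy)-4-methoxy-3-methylphenyl]-1-methoxy-2-methyl-1,3-bis(trimethylsilyloxy)penta-1,3-diene (C1=C2 geometry undefined) | C[Si](C)(C)O\C(=C/Cc1c(OCc2ccccc2)c(C)c(OC)cc1OCc1ccccc1)C(C)=C(OC)O[Si](C)(C)C | intermediate
13 | benzyl alcohol | OCc1ccccc1 | starting material
14 | trichloroethylene | ClC=C(Cl)Cl | starting material
15 | potassium benzyloxide | [K+].[O-]Cc1ccccc1 | intermediate (not isolated)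
16 | dichloroacetylene | ClC#CCl | intermediate (not isolated)
17 | benzyl (E)-1,2-dichlorovinyl ether | Cl/C=C(/Cl)OCc1ccccc1 | intermediate
18 | butanal | CCCC=O | starting material
19 | benzyl chloroethynyl ether | ClC#COCc1ccccc1 | intermediate (not isolated)
20 | lithium benzyloxyacetylide | [Li]C#COCc1ccccc1 | intermediate (not isolated)
21 | 1-(benzyloxy)hex-1-yn-3-ol (racemic) | CCCC(O)C#COCc1ccccc1 | intermediate
22 | 1-(benzyloxy)hex-1-yn-3-one | CCCC(=O)C#COCc1ccccc1 | intermediate
23 | 1-[2-(benzyloxy)-3-{[2,6-bis(benzyloxy)-4-methoxy-3-methylphenyl]methyl}-6-methoxy-5-methyl-4,6-bis(trimethylsilyloxy)cyclohexa-1,4-dien-1-yl]butan-1-one (stereoisomer mixture) | CCCC(=O)C1=C(OCc2ccccc2)C(Cc2c(OCc3ccccc3)c(C)c(OC)cc2OCc2ccccc2)C(O[Si](C)(C)C)=C(C)C1(OC)O[Si](C)(C)C | intermediate (not isolated)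
24 | 1-[2-(benzyloxy)-3-{[2,6-bis(benzyloxy)-4-methoxy-3-methylphenyl]methyl}-4,6-dihydroxy-5-methylphenyl]butan-1-one | CCCC(=O)c1c(O)c(C)c(O)c(Cc2c(OCc3ccccc3)c(C)c(OC)cc2OCc2ccccc2)c1OCc1ccccc1 | intermediate
25 | 1-{3-[(2,6-dihydroxy-4-methoxy-3-methylphenyl)methyl]-2,4,6-trihydroxy-5-methylphenyl}butan-1-one | CCCC(=O)c1c(O)c(C)c(O)c(Cc2c(O)c(C)c(OC)cc2O)c1O | intermediate
26 | butanenitrile | CCCC#N | starting material
27 | 1-{3-[(3-butanoyl-2,4,6-trihydroxy-5-methylphenyl)methyl]-2,4-dihydroxy-6-methoxy-5-methylphenyl}butan-1-iminium chloride | CCCC(=[NH2+])c1c(O)c(Cc2c(O)c(C)c(O)c(C(=O)CCC)c2O)c(O)c(C)c1OC.[Cl-] | intermediate (not isolated)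
28 | 1-{3-[(3-butanoyl-2,6-dihydroxy-4-methoxy-5-methylphenyl)methyl]-2,4,6-trihydroxy-5-methylphenyl}butan-1-one | CCCC(=O)c1c(O)c(C)c(O)c(Cc2c(O)c(C)c(OC)c(C(=O)CCC)c2O)c1O | target

**Totals.** Total step count: 13. Longest linear sequence: 10 steps (steps 1 to 7, then 11, 12, 13).

**Steps most likely to fail**

1. Step 11 (the labelled step).
   - What may go wrong: the donor-substituted alkyne may react too slowly at temperatures the benzyl alkynyl ether tolerates. Sigmatropic benzyl migration, hydrolysis of the diene, or bond formation through C2 of the diene could then overtake the cycloaddition.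
   - Fallback (known chemistry: Friedel–Crafts benzylation of an acylphloroglucinol): it sets out from aldehyde 5 and starting material 1 and returns at 25. Aldehyde 5 would be reduced with NaBH4 (MeOH–THF, 0 °C) to [2,6-bis(benzyloxy)-4-methoxy-3-methylphenyl]methanol F1. Separately, 1 would be C-acylated with butanoyl chloride and AlCl3 (nitrobenzene–CH2Cl2) to 1-(2,4,6-trihydroxy-3-methylphenyl)butan-1-one F2; its two free ring carbons are equivalent. Slow addition of F1 to an excess of F2 with catalytic TsOH in MeCN at 0 °C should alkylate the single free ring carbon of F2 and give 1-[3-{[2,6-bis(benzyloxy)-4-methoxy-3-methylphenyl]methyl}-2,4,6-trihydroxy-5-methylphenyl]butan-1-one F3. Hydrogenolysis of F3 (H2, Pd/C) would give 25, and step 13 completes the route.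

2. Step 13.
   - What may go wrong: acid-promoted cleavage or scrambling of the methylene bridge, O-imidate formation on the free phenols, or incomplete conversion of a poorly soluble polyphenol.
   - Fallback: it sets out from 24 and returns at 28, with the acylation done on a fully protected substrate. The two free phenols of 24 would be benzylated (BnBr, K2CO3, DMF, 60 °C) to 1-[2,4,6-tris(benzyloxy)-3-{[2,6-bis(benzyloxy)-4-methoxy-3-methylphenyl]methyl}-5-methylphenyl]butan-1-one F4. Its only activated aromatic C–H (C5' of ring B) would then be acylated with butanoic acid and trifluoroacetic anhydride (CH2Cl2, 0→20 °C), a Friedel–Crafts acylation through the mixed anhydride, to give 1-[2,4,6-tris(benzyloxy)-3-{[2,6-bis(benzyloxy)-3-butanoyl-4-methoxy-5-methylphenyl]methyl}-5-methylphenyl]butan-1-one F5. Hydrogenolysis of all five benzyl ethers (H2, Pd/C) would give 28.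

3. Step 10.
   - What may go wrong: hydration of the ynol ether or Meyer–Schuster rearrangement of the alkoxy-propargylic alcohol during oxidation and isolation.
   - Fallback: it sets out from 17 and returns at 22 without passing through 21. Lithium acetylide 20, generated as in step 9, would be acylated with purchased N-methoxy-N-methylbutanamide (THF, −78→−20 °C, cold NaHCO3 quench); collapse of the chelated adduct on work-up gives 22 directly. No new isolated compound is formed.

**Further compounds**

F1 | step 11 | [2,6-bis(benzyloxy)-4-methoxy-3-methylphenyl]methanol | OCc1c(OCc2ccccc2)c(C)c(OC)cc1OCc1ccccc1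
F2 | step 11 | 1-(2,4,6-trihydroxy-3-methylphenyl)butan-1-one | CCCC(=O)c1c(O)cc(O)c(C)c1O
F3 | step 11 | 1-[3-{[2,6-bis(benzyloxy)-4-methoxy-3-methylphenyl]methyl}-2,4,6-trihydroxy-5-methylphenyl]butan-1-one | CCCC(=O)c1c(O)c(C)c(O)c(Cc2c(OCc3ccccc3)c(C)c(OC)cc2OCc2ccccc2)c1O
F4 | step 13 | 1-[2,4,6-tris(benzyloxy)-3-{[2,6-bis(benzyloxy)-4-methoxy-3-methylphenyl]methyl}-5-methylphenyl]butan-1-one | CCCC(=O)c1c(OCc2ccccc2)c(C)c(OCc2ccccc2)c(Cc2c(OCc3ccccc3)c(C)c(OC)cc2OCc2ccccc2)c1OCc1ccccc1
F5 | step 13 | 1-[2,4,6-tris(benzyloxy)-3-{[2,6-bis(benzyloxy)-3-butanoyl-4-methoxy-5-methylphenyl]methyl}-5-methylphenyl]butan-1-one | CCCC(=O)c1c(OCc2ccccc2)c(C)c(OCc2ccccc2)c(Cc2c(OCc3ccccc3)c(C)c(OC)c(C(=O)CCC)c2OCc2ccccc2)c1OCc1ccccc1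
F0 | step 10 | none | none
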